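## The problem

The target 15 is an acyclic bis-bibenzyl. Ring A (3-methoxyphenyl) and ring B are joined by one CH2CH2 bridge, ring C and ring D (3-hydroxyphenyl) by a second, and a single diaryl ether oxygen links ring B C3 to ring C C1' (ring B: bridge at C1, hydroxyl at C4; ring C: bridge at C4'). There is no stereocentre and no ring to close, so the task is one of regio- and chemoselectivity only. The ether must sit ortho to the ring B hydroxyl and para to the ring C bridge, and the three phenolic oxygens must end up differentiated: a methyl ether on ring A, free hydroxyls on rings B and D. The two halves are nearly identical 4-(2-arylethyl)phenols that differ only in a remote O-substituent, so a method that unites them as phenols must tell them apart and fix which supplies carbon and which supplies oxygen. The electron-rich rings A and D invite electrophilic halogenation and over-oxidation, and the benzylic CH2 groups para to a phenolic oxygen can be lost to quinone methide formation. The group protecting the ring D oxygen must come off without the Lewis acids that would also cleave the ring A methyl ether. The enabling feature is that ring B is a para-alkylphenol whose ortho carbon C3 carries the oxygen of a second para-alkylphenol (ring C). That is the ortho C–O linkage that phenol oxidation creates once carbon–carbon coupling is blocked.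

## Retrosynthesis

**15 back to 14.** No skeletal bond is cut. A bromine is placed on ring B C5, two chlorines on ring C flanking the ether oxygen (C2', C6'), and a benzyl group on the ring D oxygen, giving 14. The halogens are the traces of the coupling chemistry and the benzyl group is the one protecting group of the route. All four are hydrogenolysable in a single operation that leaves the methyl ether alone. The forward reaction must remove one C–Br, two C–Cl and one O–benzyl bond completely.

**14 back to 13.** Ring B of 14 is dearomatised by putting the bromine back on C3, the carbon that carries the ether oxygen. This gives the 6-aryloxy-6-bromocyclohexa-2,4-dienone 13. Forward, a two-electron reduction must expel bromide and not aryloxide, after which the dienolate is simply the phenolate of 14. The stereocentre of 13 is of no consequence.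

**13 back to 6 and 12.** The ring B C3–O bond is cut, giving two complete bibenzyl phenols, the ring A–B unit 6 and the ring C–D unit 12.
- Cutting the other ether bond (O–ring C C1') calls for an Ullmann or nucleophilic aromatic substitution in which ring B must appear as a differentiated catechol, so the likeness of the two halves is lost.
- Cutting a bridge first leaves the ether still to be made.
- The oxidative cut alone reduces the problem to two para-substituted phenols made by the same chemistry.

The ortho halogens are required to block carbon–carbon coupling, but they must not be the same on both partners. With bromine on both, the phenols would be electronically indistinguishable. Four dimers would form, and the cross-product of reversed direction would be an isomer of 13 leading to an isomer of 15 that differs only in which end carries the methyl group. An excess of the ring C–D phenol would then favour that wrong isomer, because the phenol in excess is the one mostly oxidised. Ring B therefore carries bromine (6) and ring C chlorine (12). The bromophenol should be oxidised at the lower potential and the chlorophenol, in excess, should act as the oxygen nucleophile. The forward reaction must oxidise 6 only and join it through a bromine-bearing ortho carbon.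

**6 back to 5, then to 2 (ylide 4) and 3, then to 1.** The saturated bridge of 6 is traced to the stilbene 5, and the C=C bond is cut by a Wittig disconnection into phosphonium salt 2 (from benzyl bromide 1, through ylide 4) and 3,5-dibromo-4-hydroxybenzaldehyde 3. The bromines are bought on 3 so that no electrophilic bromination is run in the presence of ring A. The price is an olefination on a free phenol aldehyde and a reduction of 5 that must spare two aryl bromides, which points to diimide.

**12 back to 11, then to 8 (ylide 10) and 9, then to 7.** The same two cuts lead from 12 through stilbene 11 to phosphonium salt 8 (from benzyl bromide 7, through ylide 10) and 3,5-dichloro-4-hydroxybenzaldehyde 9. Diimide here also spares the benzyl ether and the aryl chlorides. Both halves are thus made by one three-step sequence from four commercial compounds.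

## Roads not taken

**Alternative 1:** Ring B itself is cut, at the C2–C3 and C5–C6 bonds of a cyclohexenone.
- Forward key step: a Robinson annulation in which 1-(4-{2-[3-(benzyloxy)phenyl]ethyl}phenoxy)propan-2-one A1 adds in a Michael reaction, through its aryloxy-bearing carbon, to 4-(3-methoxyphenyl)-2-methylidenebutanal A2. The methyl ketone then condenses with the aldehyde to close 6-aryloxy-4-[2-(3-methoxyphenyl)ethyl]cyclohex-2-en-1-one A3 as a diastereomer mixture. Dehydrogenation would give the phenol A4 and hydrogenolysis would give 15.
- Merits: the ether oxygen ends ortho to the future hydroxyl by construction, there are no halogens, and there is no cross-coupling statistics. In certainty of constitution it is better than the chosen plan.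
- Weak points: it builds a benzene ring that can be bought. A2 is a polymerisation-prone 2-substituted acrolein that must first be made. A3 is two hydrogens short of the phenol, and its dehydrogenation must spare two CH2CH2 bridges. It must also outrun the redox-neutral loss of the ring C phenol from A3, which aromatises ring B without the ether.
- Comparison: the sequence is longer and trades one selectivity gamble for another. The chosen plan keeps all four rings aromatic throughout and forms the ether in the last skeletal step.

**Alternative 2:** The ring C–ring D bridge is cut as a stilbene C=C bond and the ether is made earlier.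
- Forward key step: the N-unsubstituted hydrazone (E)-[3-(benzyloxy)benzylidene]hydrazine A7 acts as a carbanion equivalent towards 4-{2-(benzyloxy)-5-[2-(3-methoxyphenyl)ethyl]phenoxy}benzaldehyde A6 under [Ru(p-cymene)Cl2]2, a bisphosphine and base. With loss of N2 and water it gives the (E)-stilbene A8, which one hydrogenation converts into 15. A6 would come from the phenol 2-(benzyloxy)-5-[2-(3-methoxyphenyl)ethyl]phenol A5 by nucleophilic aromatic substitution.
- Merits: the ether is formed with no question of direction or homocoupling, there are no halogens to remove, and the end game is a single clean hydrogenation. In reliability, and probably in total step count, this road is at least as good as the chosen one.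
- Weak points: A5 needs a ring B building block whose two catechol oxygens are told apart from the start. Free hydrazones of aryl aldehydes drift to azines or Wolff–Kishner reduction. The ruthenium step does nothing that a Wittig reaction of A6 with ylide 10 would not do.
- Comparison: the chosen plan sets full convergence against it. Two complete bibenzyls made by identical operations are united at the last skeletal step, no differentiated catechol is needed, and the coupling follows the presumed biogenesis, so any pair of para-alkylphenols could be joined the same way.

**Alternative 3:** The bond between the bridge CH2 and ring B C1 is cut.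
- Forward key step: 2-(3-methoxyphenyl)ethylmagnesium bromide A11 adds 1,2 to the carbonyl of the quinone monoketal 3-(4-{2-[3-(benzyloxy)phenyl]ethyl}phenoxy)-4,4-dimethoxycyclohexa-2,5-dien-1-one A10. The product is the tertiary alcohol A12, to be reductively aromatised and debenzylated.
- Merits: the carbon–carbon bond formation is strongly driven and the substitution pattern of ring B is fixed beforehand.
- Weak points: A10 has to be made by oxidation of 3-(4-{2-[3-(benzyloxy)phenyl]ethyl}phenoxy)-4-methoxyphenol A9, which already contains the diaryl ether, so the hard bond is only moved to an earlier conventional coupling. The carbonyl of A10 is part of a vinylogous ester, so conjugate addition followed by loss of aryloxide can destroy the ether. A12 needs ketal hydrolysis and a two-electron reduction, under which acid-induced 1,2-shift of the arylethyl group competes.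
- Comparison: every bond formation is polar and free of statistics, which the chosen plan cannot claim. The route is longer, however, carries redox adjustments on ring B and still owes a separate ether synthesis.

Key step: step 7

## Route

Remark: ring B is numbered with the bridge carbon as C1, the ether carbon as C3 and the hydroxyl carbon as C4; ring C with the ether carbon as C1' and the bridge carbon as C4'. Compounds 1, 3, 7 and 9 are taken to be commercial.

Step 1
Reactants: 1 3-methoxybenzyl bromide
Product: 2 (3-methoxybenzyl)triphenylphosphonium bromide
Conditions: PPh3, toluene, reflux; filtration of the salt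
Reagents that add atoms: triphenylphosphine, c1ccc(cc1)P(c1ccccc1)c1ccccc1
Why: SN2 quaternisation of a primary benzylic bromide by the phosphine; the salt should crystallise from toluene.

Step 2
Reactants: 2 (3-methoxybenzyl)triphenylphosphonium bromide; 3 3,5-dibromo-4-hydroxybenzaldehyde
Product: 5 2,6-dibromo-4-[2-(3-methoxyphenyl)ethenyl]phenol (E/Z mixture), via (3-methoxybenzylidene)triphenylphosphorane 4 (not isolated)
Conditions: 2 (1.3 equiv), t-BuOK (2.5 equiv), THF, 0 °C; then 3, rt to 50 °C; aq. NH4Cl
Reagents that add atoms: none
Why: Wittig olefination with a semi-stabilised benzylic ylide; the extra base first converts the acidic phenol into its phenolate, which the two ortho bromines make a weak donor, so the aldehyde should still react. The alkene geometry is irrelevant because the double bond is reduced next.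

Step 3
Reactants: 5 2,6-dibromo-4-[2-(3-methoxyphenyl)ethenyl]phenol (E/Z mixture)
Product: 6 2,6-dibromo-4-[2-(3-methoxyphenyl)ethyl]phenol
Conditions: TsNHNH2, NaOAc, THF–H2O, reflux
Reagents that add atoms: none
Why: Diimide reduction; diimide released from the sulfonyl hydrazide transfers two hydrogens to the C=C bond of both stilbene isomers in a concerted step and leaves the aryl C–Br bonds, which hydrogenation over palladium would cleave, untouched.

Step 4
Reactants: 7 3-(benzyloxy)benzyl bromide
Product: 8 [3-(benzyloxy)benzyl]triphenylphosphonium bromide
Conditions: PPh3, toluene, reflux; filtration of the salt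
Reagents that add atoms: triphenylphosphine, c1ccc(cc1)P(c1ccccc1)c1ccccc1
Why: SN2 quaternisation as in step 1; the aryl benzyl ether is inert.

Step 5
Reactants: 8 [3-(benzyloxy)benzyl]triphenylphosphonium bromide; 9 3,5-dichloro-4-hydroxybenzaldehyde
Product: 11 4-{2-[3-(benzyloxy)phenyl]ethenyl}-2,6-dichlorophenol (E/Z mixture), via [3-(benzyloxy)benzylidene]triphenylphosphorane 10 (not isolated)
Conditions: 8 (1.3 equiv), t-BuOK (2.5 equiv), THF, 0 °C; then 9, rt to 50 °C; aq. NH4Cl
Reagents that add atoms: none
Why: Wittig olefination as in step 2, here on the dichlorophenolate aldehyde; the alkene geometry is again irrelevant.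

Step 6
Reactants: 11 4-{2-[3-(benzyloxy)phenyl]ethenyl}-2,6-dichlorophenol (E/Z mixture)
Product: 12 4-{2-[3-(benzyloxy)phenyl]ethyl}-2,6-dichlorophenol
Conditions: TsNHNH2, NaOAc, THF–H2O, reflux
Reagents that add atoms: none
Why: Diimide reduction as in step 3; it saturates the stilbene and spares both the aryl C–Cl bonds and the benzyl ether that catalytic hydrogenation would remove.

Step 7
Reactants: 6 2,6-dibromo-4-[2-(3-methoxyphenyl)ethyl]phenol; 12 4-{2-[3-(benzyloxy)phenyl]ethyl}-2,6-dichlorophenol
Product: 13 6-(4-{2-[3-(benzyloxy)phenyl]ethyl}-2,6-dichlorophenoxy)-2,6-dibromo-4-[2-(3-methoxyphenyl)ethyl]cyclohexa-2,4-dien-1-one (racemic)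
Conditions: 12 (3 equiv), LiClO4 (0.1 M), MeOH, glassy-carbon anode, Pt-wire cathode, undivided cell, rt; potential held at the foot of the anodic wave of 6 (set by cyclic voltammetry of 6 and 12), slow addition of 6, 2 F per mol of 6; extractive work-up, crude 13 carried on
Reagents that add atoms: none
Why: At a potential held at the first wave of 6, the dibromophenol (as the phenolate formed by cathodically generated methoxide) should lose two electrons via its phenoxyl radical to a phenoxonium-type species, while the dichlorophenol 12, expected to be oxidised at a somewhat higher potential and present in excess, acts as nucleophile. The oxygen of 12 adds to a bromine-bearing ortho carbon of oxidised 6, forming the ring B C3–O bond and the 6-aryloxy-6-bromocyclohexa-2,4-dienone 13. The closest known reaction type is the anodic or Tl(NO3)3 oxidation of 2,6-dihalo-4-alkylphenols to ortho-aryloxy halodienones, including mixed bromo/chloro pairs in which the brominated ring is the one oxidised. No ring is closed; the one new stereocentre (C6, carrying Br and the aryloxy group) forms without control, so 13 is racemic, and it is erased in step 8. Oxygen–carbon over carbon–carbon coupling is secured by the four ortho halogens, and ortho over para attack by the bridge at the para carbon. Cross over homo coupling and the right direction rest on the Br/Cl difference in potential, the excess of 12, the slow addition of 6 and the charge limit. The working potential lies well below that of the alkoxyarene rings A and D. Should direction be imperfect, the reversed product differs from 13 in halogen content and is not an isomer, so it can be detected and separated.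

Step 8
Reactants: 13 6-(4-{2-[3-(benzyloxy)phenyl]ethyl}-2,6-dichlorophenoxy)-2,6-dibromo-4-[2-(3-methoxyphenyl)ethyl]cyclohexa-2,4-dien-1-one (racemic)
Product: 14 2-(4-{2-[3-(benzyloxy)phenyl]ethyl}-2,6-dichlorophenoxy)-6-bromo-4-[2-(3-methoxyphenyl)ethyl]phenol
Conditions: Zn powder, AcOH, THF, 0 °C to rt; chromatography (excess 12 recovered)
Reagents that add atoms: none
Why: Reductive dehalogenation of an α-bromo ketone; zinc transfers two electrons, bromide leaves the quaternary carbon as the better leaving group, and the resulting dienolate is the phenolate of 14, so ring B rearomatises with its hydroxyl between the new ether and the remaining bromine. Aryl halides and the benzyl ether do not react with zinc in acetic acid at this temperature.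

Step 9
Reactants: 14 2-(4-{2-[3-(benzyloxy)phenyl]ethyl}-2,6-dichlorophenoxy)-6-bromo-4-[2-(3-methoxyphenyl)ethyl]phenol
Product: 15 2-{4-[2-(3-hydroxyphenyl)ethyl]phenoxy}-4-[2-(3-methoxyphenyl)ethyl]phenol
Conditions: H2 (1 atm), 10% Pd/C, Et3N (5 equiv), MeOH–EtOAc, rt
Reagents that add atoms: none
Why: Catalytic hydrogenolysis; palladium on carbon with an amine as acid scavenger cleaves aryl C–Br and C–Cl bonds and the phenolic benzyl ether, while the methyl ether and the diaryl ether are inert. Products from any homodimer carried through differ from 15 in the number of free hydroxyls and should separate easily here.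

## Compound list

1 | 3-methoxybenzyl bromide | COc1cccc(CBr)c1 | starting material
2 | (3-methoxybenzyl)triphenylphosphonium bromide | COc1cccc(C[P+](c2ccccc2)(c2ccccc2)c2ccccc2)c1.[Br-] | intermediate
3 | 3,5-dibromo-4-hydroxybenzaldehyde | O=Cc1cc(Br)c(O)c(Br)c1 | starting material
4 | (3-methoxybenzylidene)triphenylphosphorane | COc1cccc(C=P(c2ccccc2)(c2ccccc2)c2ccccc2)c1 | intermediate (not isolated)
5 | 2,6-dibromo-4-[2-(3-methoxyphenyl)ethenyl]phenol (E/Z mixture) | COc1cccc(C=Cc2cc(Br)c(O)c(Br)c2)c1 | intermediate
6 | 2,6-dibromo-4-[2-(3-methoxyphenyl)ethyl]phenol | COc1cccc(CCc2cc(Br)c(O)c(Br)c2)c1 | intermediate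
7 | 3-(benzyloxy)benzyl bromide | BrCc1cccc(OCc2ccccc2)c1 | starting material
8 | [3-(benzyloxy)benzyl]triphenylphosphonium bromide | [Br-].c1ccc(COc2cccc(C[P+](c3ccccc3)(c3ccccc3)c3ccccc3)c2)cc1 | intermediate
9 | 3,5-dichloro-4-hydroxybenzaldehyde | O=Cc1cc(Cl)c(O)c(Cl)c1 | starting material
10 | [3-(benzyloxy)benzylidene]triphenylphosphorane | c1ccc(COc2cccc(C=P(c3ccccc3)(c3ccccc3)c3ccccc3)c2)cc1 | intermediate (not isolated)
11 | 4-{2-[3-(benzyloxy)phenyl]ethenyl}-2,6-dichlorophenol (E/Z mixture) | Oc1c(Cl)cc(C=Cc2cccc(OCc3ccccc3)c2)cc1Cl | intermediate
12 | 4-{2-[3-(benzyloxy)phenyl]ethyl}-2,6-dichlorophenol | Oc1c(Cl)cc(CCc2cccc(OCc3ccccc3)c2)cc1Cl | intermediate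
13 | 6-(4-{2-[3-(benzyloxy)phenyl]ethyl}-2,6-dichlorophenoxy)-2,6-dibromo-4-[2-(3-methoxyphenyl)ethyl]cyclohexa-2,4-dien-1-one (racemic) | COc1cccc(CCC2=CC(Br)(Oc3c(Cl)cc(CCc4cccc(OCc5ccccc5)c4)cc3Cl)C(=O)C(Br)=C2)c1 | intermediate
14 | 2-(4-{2-[3-(benzyloxy)phenyl]ethyl}-2,6-dichlorophenoxy)-6-bromo-4-[2-(3-methoxyphenyl)ethyl]phenol | COc1cccc(CCc2cc(Br)c(O)c(Oc3c(Cl)cc(CCc4cccc(OCc5ccccc5)c4)cc3Cl)c2)c1 | intermediate
15 | 2-{4-[2-(3-hydroxyphenyl)ethyl]phenoxy}-4-[2-(3-methoxyphenyl)ethyl]phenol | COc1cccc(CCc2ccc(O)c(Oc3ccc(CCc4cccc(O)c4)cc3)c2)c1 | target

## Step count and least certain steps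

Total step count: 9. Longest linear sequence: 6 steps (1, 2, 3, 7, 8, 9 or 4, 5, 6, 7, 8, 9).

**Step 7 (key step).**
- Risk: loss of chemoselectivity in the oxidation. If electron or hydrogen exchange between oxidised 6 and unoxidised 12 outruns C–O bond formation, both phenols become oxidised and the mixture drifts towards the statistical set of dimers, with homocoupling of 6 and coupling in the reverse direction. Capture of the oxidised phenol by methanol at the para or benzylic carbon is a second drain.
- Fallback (sets out from 6 and 8, returns at 15): the ether is made by copper chemistry and the ring C–D bridge afterwards. 6 is O-benzylated (benzyl bromide, K2CO3, DMF) to 2-(benzyloxy)-1,3-dibromo-5-[2-(3-methoxyphenyl)ethyl]benzene F1. One of its two equivalent bromides is replaced by 4-hydroxybenzaldehyde in an Ullmann ether synthesis (CuI, picolinic acid, K3PO4, DMSO, 90 °C), giving 4-{2-(benzyloxy)-3-bromo-5-[2-(3-methoxyphenyl)ethyl]phenoxy}benzaldehyde F2. A Wittig reaction with ylide 10, made from 8 and t-BuOK in THF, gives 2-(benzyloxy)-1-(4-{2-[3-(benzyloxy)phenyl]ethenyl}phenoxy)-3-bromo-5-[2-(3-methoxyphenyl)ethyl]benzene F3 as an E/Z mixture. H2, Pd/C and Et3N in MeOH–EtOAc then saturate the alkene and cleave the remaining C–Br bond and both benzyl ethers to reach 15.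

**Step 9.**
- Risk: incomplete hydrogenolysis through mutual interference. The amine needed to drive the removal of the two aryl chlorides can slow cleavage of the benzyl ether, and halide build-up can stall the catalyst, leaving partly dehalogenated or still benzylated material.
- Fallback (sets out from 14, returns at 15): the two tasks are separated and done by different mechanisms. The benzyl ether is cleaved with BCl3 and pentamethylbenzene in CH2Cl2 at −78 °C, which should spare the methyl ether at this temperature, to give 2-bromo-6-{2,6-dichloro-4-[2-(3-hydroxyphenyl)ethyl]phenoxy}-4-[2-(3-methoxyphenyl)ethyl]phenol F4. Its three halogens are then removed by transfer hydrodehalogenation (HCO2NH4, Pd/C, MeOH, reflux) to give 15.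

**Step 8.**
- Risk: reductive cleavage in the wrong sense, in which electron transfer to the dienone expels aryloxide instead of bromide and returns the two monomers, and decomposition of the crude dienone on handling.
- Fallback (sets out from 13, returns at 14): the bromine is removed as a positive halogen instead of by a metal. Treatment of crude 13 with NaI in AcOH–THF, followed by Na2S2O3 work-up, should give 14 by attack of iodide on the bromine, a path on which the aryloxy group cannot leave. This fallback makes no new compound (F0).

**Step 2.**
- Risk: sluggish or incomplete olefination, because the aldehyde is present as a poorly soluble phenolate, a vinylogous carboxylate of lowered electrophilicity.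
- Fallback (sets out from 2, returns at 6): the phenol is carried protected and the bromines are introduced last. Ylide 4 from 2 is combined with 4-(benzyloxy)benzaldehyde to give 1-(benzyloxy)-4-[2-(3-methoxyphenyl)ethenyl]benzene F5 as an E/Z mixture. H2 and Pd/C in EtOAc–MeOH reduce the alkene and cleave the benzyl ether to give 4-[2-(3-methoxyphenyl)ethyl]phenol F6. N-Bromosuccinimide (2 equiv) with catalytic i-Pr2NH in CH2Cl2, an ortho-selective bromination of phenols that should leave the methoxyarene ring A alone, then gives 6.

**Step 5.**
- Risk: the same deactivation of the aldehyde by its phenolate. Here the ring D benzyl ether rules out the hydrogenation-based remedy used for step 2.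
- Fallback (sets out from 9, using ylide 10 from 8; returns at 12): 9 is protected with chloromethyl methyl ether and i-Pr2NEt in CH2Cl2 as 3,5-dichloro-4-(methoxymethoxy)benzaldehyde F7. A Wittig reaction with ylide 10 gives 1-(benzyloxy)-3-{2-[3,5-dichloro-4-(methoxymethoxy)phenyl]ethenyl}benzene F8 as an E/Z mixture. Diimide reduction (TsNHNH2, NaOAc, THF–H2O, reflux) gives 1-(benzyloxy)-3-{2-[3,5-dichloro-4-(methoxymethoxy)phenyl]ethyl}benzene F9. HCl in MeOH at 50 °C removes the acetal to give 12.

## Further compounds

F1 | step 7 | 2-(benzyloxy)-1,3-dibromo-5-[2-(3-methoxyphenyl)ethyl]benzene | COc1cccc(CCc2cc(Br)c(OCc3ccccc3)c(Br)c2)c1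
F2 | step 7 | 4-{2-(benzyloxy)-3-bromo-5-[2-(3-methoxyphenyl)ethyl]phenoxy}benzaldehyde | COc1cccc(CCc2cc(Br)c(OCc3ccccc3)c(Oc3ccc(C=O)cc3)c2)c1
F3 | step 7 | 2-(benzyloxy)-1-(4-{2-[3-(benzyloxy)phenyl]ethenyl}phenoxy)-3-bromo-5-[2-(3-methoxyphenyl)ethyl]benzene (E/Z mixture) | COc1cccc(CCc2cc(Br)c(OCc3ccccc3)c(Oc3ccc(C=Cc4cccc(OCc5ccccc5)c4)cc3)c2)c1
F4 | step 9 | 2-bromo-6-{2,6-dichloro-4-[2-(3-hydroxyphenyl)ethyl]phenoxy}-4-[2-(3-methoxyphenyl)ethyl]phenol | COc1cccc(CCc2cc(Br)c(O)c(Oc3c(Cl)cc(CCc4cccc(O)c4)cc3Cl)c2)c1
F0 | step 8 | none | none
F5 | step 2 | 1-(benzyloxy)-4-[2-(3-methoxyphenyl)ethenyl]benzene (E/Z mixture) | COc1cccc(C=Cc2ccc(OCc3ccccc3)cc2)c1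
F6 | step 2 | 4-[2-(3-methoxyphenyl)ethyl]phenol | COc1cccc(CCc2ccc(O)cc2)c1
F7 | step 5 | 3,5-dichloro-4-(methoxymethoxy)benzaldehyde | COCOc1c(Cl)cc(C=O)cc1Cl
F8 | step 5 | 1-(benzyloxy)-3-{2-[3,5-dichloro-4-(methoxymethoxy)phenyl]ethenyl}benzene (E/Z mixture) | COCOc1c(Cl)cc(C=Cc2cccc(OCc3ccccc3)c2)cc1Cl
F9 | step 5 | 1-(benzyloxy)-3-{2-[3,5-dichloro-4-(methoxymethoxy)phenyl]ethyl}benzene | COCOc1c(Cl)cc(CCc2cccc(OCc3ccccc3)c2)cc1Cl
A1 | alternative 1 | 1-(4-{2-[3-(benzyloxy)phenyl]ethyl}phenoxy)propan-2-one | CC(=O)COc1ccc(CCc2cccc(OCc3ccccc3)c2)cc1
A2 | alternative 1 | 4-(3-methoxyphenyl)-2-methylidenebutanal | COc1cccc(CCC(=C)C=O)c1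
A3 | alternative 1 | 6-(4-{2-[3-(benzyloxy)phenyl]ethyl}phenoxy)-4-[2-(3-methoxyphenyl)ethyl]cyclohex-2-en-1-one (diastereomer mixture, racemic) | COc1cccc(CCC2C=CC(=O)C(Oc3ccc(CCc4cccc(OCc5ccccc5)c4)cc3)C2)c1
A4 | alternative 1 | 2-(4-{2-[3-(benzyloxy)phenyl]ethyl}phenoxy)-4-[2-(3-methoxyphenyl)ethyl]phenol | COc1cccc(CCc2ccc(O)c(Oc3ccc(CCc4cccc(OCc5ccccc5)c4)cc3)c2)c1
A5 | alternative 2 | 2-(benzyloxy)-5-[2-(3-methoxyphenyl)ethyl]phenol | COc1cccc(CCc2ccc(OCc3ccccc3)c(O)c2)c1
A6 | alternative 2 | 4-{2-(benzyloxy)-5-[2-(3-methoxyphenyl)ethyl]phenoxy}benzaldehyde | COc1cccc(CCc2ccc(OCc3ccccc3)c(Oc3ccc(C=O)cc3)c2)c1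
A7 | alternative 2 | (E)-[3-(benzyloxy)benzylidene]hydrazine | N/N=C/c1cccc(OCc2ccccc2)c1
A8 | alternative 2 | 1-(benzyloxy)-2-(4-{(E)-2-[3-(benzyloxy)phenyl]ethenyl}phenoxy)-4-[2-(3-methoxyphenyl)ethyl]benzene | COc1cccc(CCc2ccc(OCc3ccccc3)c(Oc3ccc(/C=C/c4cccc(OCc5ccccc5)c4)cc3)c2)c1
A9 | alternative 3 | 3-(4-{2-[3-(benzyloxy)phenyl]ethyl}phenoxy)-4-methoxyphenol | COc1ccc(O)cc1Oc1ccc(CCc2cccc(OCc3ccccc3)c2)cc1
A10 | alternative 3 | 3-(4-{2-[3-(benzyloxy)phenyl]ethyl}phenoxy)-4,4-dimethoxycyclohexa-2,5-dien-1-one | COC1(OC)C=CC(=O)C=C1Oc1ccc(CCc2cccc(OCc3ccccc3)c2)cc1
A11 | alternative 3 | 2-(3-methoxyphenyl)ethylmagnesium bromide | COc1cccc(CC[Mg]Br)c1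
A12 | alternative 3 | 3-(4-{2-[3-(benzyloxy)phenyl]ethyl}phenoxy)-4,4-dimethoxy-1-[2-(3-methoxyphenyl)ethyl]cyclohexa-2,5-dien-1-ol (racemic) | COc1cccc(CCC2(O)C=CC(OC)(OC)C(Oc3ccc(CCc4cccc(OCc5ccccc5)c4)cc3)=C2)c1
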